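## Structural features

The target (25) is an isoflavone: a benzo-fused 4-pyranone (rings A and C) that carries ring B at C3 through the C3–C1' bond. Ring B is resorcinol-derived, and a 2,2-dimethyl-2H-pyran (ring D) is fused to it linearly at C4'–C5', with the oxygen on C4' and the styrenic carbon C4'' on C5'. Ring A is pentasubstituted and 1,2,4-trioxygenated: O1 on C8a, a free hydroxyl on C8, a chelated hydroxyl on C5, and a 3-hydroxy-3-methylbutyl chain on C6 between C5 and C7–H. There is no stereocentre, so every problem is one of position and of functional-group tolerance.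

The fragile elements are:
- the 5,8-hydroquinone, which air oxidises to the quinone under base;
- the tertiary alcohol ortho to O5, which acid can close onto O5 to a chroman (strong acid can also scramble the 5,8- into the 5,6-dioxygenated chromone by a Wessely–Moser ring opening);
- the chromene double bond, sensitive to acid and hydrogenation;
- C2 of the isoflavone, which hydroxide attacks.

The real difficulties are to dress ring A so that O1 and O5 cannot be interchanged, and to fuse ring D toward C5' and not toward C3', which lies between the two ring-B oxygens. The key step uses the fact that C4'' is bonded to C5', a carbon ortho to O4' and para to O2'. An O4' 1,1-dimethylpropargyl ether already holds the C4'–O and O–C2'' bonds, so only C5'–C4'' has to be made, by attack of C5' on the terminal alkyne carbon.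

## Logic of the disconnections

25 to 24: the O–Si bonds on O8 and O2' are cut. The last step must be neither acidic (chromene, tertiary alcohol beside O5) nor basic and oxidising (hydroquinone, C2), and aryl silyl ethers fall to buffered fluoride. O5 needs no group because its hydrogen bond to C4=O protects it. The forward step must exclude air and keep the phenoxides protonated.

24 to 23: the C5'–C4'' bond of ring D is cut. This removes one ring and leaves a tertiary aryl propargyl ether in which the C–O bonds of ring D are already in place. The forward step (alkyne activation by Ph3PAuNTf2) must close at C5' and not at C3', which is why O2' carries the bulkiest group in the molecule.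

23 to 21 and 22: the O4'–C2'' ether bond is cut. The five-carbon unit becomes a commercial tertiary propargylic chloride. The forward alkylation demands that O4' be the only phenol able to react: O8 and O2' are silylated and O5 is chelated and flanked on both sides.

21 to 20 to 19 to 18: only protecting-group bonds are cut (benzyl C–O on O4', Si–O on O8 and O2', acetal C–O on O5, O8 and O2'). Benzyl marks the one oxygen that must later be alkylated and leaves by hydrogenolysis before any alkyne or chromene exists. The acetals are needed for the organometallic steps and are exchanged for silicon in a single pair of steps. The acid step must spare the tertiary alcohol, and 19, a free hydroquinone, must be silylated without storage.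

18 to 13 and 17: the C3–C1' bond is cut. This divides the molecule into a ring-A iodochromone and a ring-B boronate of similar size. The forward cross-coupling must tolerate an ortho-substituted, electron-rich boronate and must not open the pyranone at C2.

13 to 11 (through 12): O1–C2 and C2–C3 are cut, and C3–I is removed; C2 becomes a one-carbon reagent. Ring C disappears and a methyl ketone remains. The forward cyclisation demands that only the oxygen destined to be O1 is free; O5 is blocked, so O1 and O5 cannot be confused.

11 to 9 to 8: the C4a–C4 bond is cut by way of the aryl iodide. The acyl carbon is placed at the only position ortho to the single free phenol, so no isomer can arise. The forward coupling has to work at a carbon flanked by two oxygen substituents and without Lewis acids.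

8 to 5 and 6 (through 7): the C6–C1''' bond is cut. The whole side chain, tertiary alcohol included, comes from a commercial alkenol. The forward alkyl–aryl coupling must proceed with two unprotected hydroxyl groups.

5 to 4 to 2 to 1: C6–I is removed, the C8a–O bond is traced to an aldehyde carbon (aldehyde-to-phenol oxidation), and the two acetals are removed. This makes the future O1 the one free hydroxyl of a hydroxyquinol whose other two oxygens come from a cheap hydroquinone aldehyde. Iodination must go para to that hydroxyl.

17 to 16 to 15 to 14: C1'–B and the two ring-B ether bonds are cut. The forward sequence needs one selective event, mono-alkylation of the hydroxyl para to bromine.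

## Other disconnections considered

Alternative 1: The cut runs through ring C at C3–C4 and O1–C2, so the heterocycle itself is the junction of a ring-A acid chloride A1 and a ring-B enamine A2 that already contains ring D. In the forward sense A1 would acylate the aryl-bearing carbon of A2. Removal of the O8a acetate in the same flask would let the phenoxide add to the amine-bearing carbon and expel the secondary amine, giving A3.
- In its favour: fragment union and ring C formation are one operation, no Pd-catalysed coupling or iodocyclisation is needed, and the acetate on O8a fixes O1 against O5 as cleanly as the free phenol does in the chosen plan.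
- Against it here: A2 must already hold the linearly fused chromene, so the C5'-versus-C3' question is only moved to an earlier, small intermediate and is not answered by the key step. A1 is a doubly ortho-substituted aroyl chloride that must be made and used in the presence of acetals and a silyl ether, and it must acylate a hindered, aryl-substituted enamine carbon. A3 carries three methoxymethyl ethers, so the final step would be an acid treatment in the presence of the chromene and of a tertiary alcohol beside O5.
- Comparison: in structure the two plans are equal on ring A. In step economy this plan is probably better by two or three steps, because ring closure and coupling coincide. In mechanism it is weaker at the end: its deprotection is acidic where the chosen plan uses buffered fluoride, and the most delicate transformation is postponed to the last step.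

Alternative 2: The cut lies inside the side chain, at C1'''–C2''' with a temporary O5–C3''' bond. The Mannich base A4 would lose its amine on heating to give the ring-A ortho-quinone methide A5, which would add the enol ether A6 in a hetero-Diels–Alder reaction to give the racemic cyclic ketal A7. Hydrolysis to the methyl ketone A8, addition of a methyl nucleophile and deprotection would follow.
- In its favour: the chain is built late from one- and three-carbon pieces; the aminomethyl group can only enter at C6 because C8 is oxygenated; the key step needs no reagent and no metal; the tertiary alcohol appears only near the end.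
- Against it here: the heating is done with the chromene present, which is itself an electron-rich alkene that can compete as the two-electron partner. Three further steps follow the key step, one of them a carbonyl addition beside the pyranone carbonyl and its electrophilic C2. The end is again an acidic removal of acetals. The step solves the side chain, which the chosen plan installs in one alkyl–aryl coupling, and leaves the two central problems (ring-A oxygen pattern, direction of ring D) untouched.
- Comparison: on structure the plans are equal, since the stereocentre of A7 is lost on hydrolysis and neither plan sets one. On mechanism this plan is equal or better in simplicity at the key step (pericyclic, metal-free). On step economy it is worse by about three steps.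

Alternative 3: The cut is the O1–C8a bond. A diacetoxyiodoarene oxidant in aqueous acetonitrile would convert the 4-methoxyphenol ring of the hydroxymethylene ketone A9 into the acylquinone A10. The enol oxygen would then add to the quinone carbon next to the acyl group (oxa-Michael, 6-endo) and tautomerise to the hydroquinone A11.
- In its favour: ring A needs only two oxygens at the outset, because the third C–O bond and ring C are made together. This would save the aldehyde-to-phenol oxidation, both iodinations and the acetal–silyl exchange of the chosen plan. A11 has O5 and O8 already free, so one silyl ether remains to be removed.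
- Against it here: A9 has a free phenol ortho to the ketone and would be expected to close onto the hydroxymethylene carbon in the ordinary isoflavone sense, giving the wrong ring, before any oxidant is added. The oxidant would meet an enolised 1,3-dicarbonyl, an electron-rich chromene and a product hydroquinone that is easier to oxidise than the starting phenol. Water could compete for the acylquinone. Ring D would again have to be in place beforehand.
- Comparison: on step economy for ring A this plan is clearly better. On structure it is equal (no stereocentre, same skeleton). On mechanism it is the riskiest of the four, because chemoselectivity rests on an oxidation in the presence of three oxidisable groups, whereas the chosen plan keeps oxidants away from the assembled molecule.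

Key step: step 16

Remarks on the chemistry (assumptions):
- The target is read as the 5,8-dihydroxy-6-alkyl isoflavone with ring D fused at C4'–C5'; the skeletons of 23 and 24 agree with this and need no correction.
- Protecting groups are redesigned: O5 is left free in 23 and 24, because a silyl ether there is hard to install beside the tertiary alcohol and is unnecessary. O8 and O2' carry triisopropylsilyl groups installed together, and the final desilylation is buffered.
- Steps 2, 4, 6 and 7 are two-stage operations in one flask; 22 is taken as a commercial reagent; 19 is used at once under argon.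

## Steps

Step 1
Reactants: 1 2,5-dihydroxybenzaldehyde
Product: 2 2,5-bis(methoxymethoxy)benzaldehyde
Conditions: MOMCl (2.6 equiv), i-Pr2NEt (3 equiv), CH2Cl2, 0 °C to 40 °C
Reagents that add atoms: chloromethyl methyl ether (MOMCl), COCCl
Why: Double O-alkylation of the phenols (acetal formation); the chelated 2-OH needs the excess and warming, and the acetal is chosen because it survives peracid, NIS and organometallic coupling and cannot migrate between neighbouring oxygens.

Step 2
Reactants: 2 2,5-bis(methoxymethoxy)benzaldehyde
Product: 4 2,5-bis(methoxymethoxy)phenol, via aryl formate 3 (not isolated)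
Conditions: mCPBA (1.3 equiv), CH2Cl2, 0 °C to rt; aq. NaHCO3/Na2S2O3 wash; then K2CO3 (cat.), MeOH, 0 °C
Reagents that add atoms: 3-chloroperoxybenzoic acid (mCPBA), OOC(=O)c1cccc(Cl)c1
Why: Baeyer–Villiger (Dakin-type) oxidation: the electron-rich aryl group migrates to give formate 3, which mild methanolysis cleaves; the aldehyde carbon is thereby replaced by the single free hydroxyl that becomes O1.

Step 3
Reactants: 4 2,5-bis(methoxymethoxy)phenol
Product: 5 4-iodo-2,5-bis(methoxymethoxy)phenol
Conditions: NIS (1.0 equiv), MeCN, −20 °C to 0 °C, dark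
Reagents that add atoms: N-iodosuccinimide (NIS), O=C1CCC(=O)N1I
Why: Electrophilic aromatic iodination para to the free hydroxyl, the most activated and least hindered position (the open ortho carbon is flanked by two oxygens); no acid is added, so the acetals survive.

Step 4
Reactants: 5 4-iodo-2,5-bis(methoxymethoxy)phenol; 6 2-methylbut-3-en-2-ol
Product: 8 4-(3-hydroxy-3-methylbutyl)-2,5-bis(methoxymethoxy)phenol, via B-alkyl-9-BBN borane 7 (not isolated)
Conditions: 6, 9-BBN (1.3 equiv), THF, 0 °C to rt; then 5, Pd(dppf)Cl2 (5 mol%), aq. K3PO4, THF/DMF, 60 °C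
Reagents that add atoms: none
Why: Anti-Markovnikov hydroboration of the terminal alkene gives 7, and B-alkyl Suzuki–Miyaura coupling with the aryl iodide forms the C6–C1''' bond, delivering the saturated hydroxylated chain in one operation.

Step 5
Reactants: 8 4-(3-hydroxy-3-methylbutyl)-2,5-bis(methoxymethoxy)phenol
Product: 9 4-(3-hydroxy-3-methylbutyl)-2-iodo-3,6-bis(methoxymethoxy)phenol
Conditions: NIS (1.05 equiv), MeCN, 0 °C, dark
Reagents that add atoms: N-iodosuccinimide (NIS), O=C1CCC(=O)N1I
Why: Second electrophilic iodination; with the para position alkylated, the only carbon ortho to the phenol is the one that becomes C4a.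

Step 6
Reactants: 9 4-(3-hydroxy-3-methylbutyl)-2-iodo-3,6-bis(methoxymethoxy)phenol
Product: 11 1-[2-hydroxy-5-(3-hydroxy-3-methylbutyl)-3,6-bis(methoxymethoxy)phenyl]ethan-1-one, via enol ether 10 (not isolated)
Conditions: tributyl(1-ethoxyethenyl)stannane (1.3 equiv), Pd2(dba)3 (2.5 mol%), P(t-Bu)3·HBF4 (10 mol%), CsF (2.2 equiv), 1,4-dioxane, 80 °C; then 0.5 M HCl, THF, 0 °C, 15 min
Reagents that add atoms: tributyl(1-ethoxyethenyl)stannane, C=C(OCC)[Sn](CCCC)(CCCC)CCCC; water, O
Why: Stille coupling of the hindered aryl iodide with an acetyl-anion equivalent (bulky electron-rich phosphine, fluoride activation), then brief hydrolysis of enol ether 10 to the methyl ketone; the acyl group is placed without Lewis acids, which the acetals and the tertiary alcohol would not tolerate.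

Step 7
Reactants: 11 1-[2-hydroxy-5-(3-hydroxy-3-methylbutyl)-3,6-bis(methoxymethoxy)phenyl]ethan-1-one
Product: 13 6-(3-hydroxy-3-methylbutyl)-3-iodo-5,8-bis(methoxymethoxy)-4H-chromen-4-one, via enaminone 12 (not isolated)
Conditions: Me2NCH(OMe)2 (3 equiv), PhMe, 90 °C; evaporate; then I2 (2 equiv), pyridine (2 equiv), CHCl3, rt
Reagents that add atoms: N,N-dimethylformamide dimethyl acetal, COC(OC)N(C)C; iodine, II
Why: Condensation of the methyl ketone with the formamide acetal gives enaminone 12, and iodine-induced cyclisation (α-iodination, conjugate addition of the only free phenol, loss of the amine) gives the 3-iodochromone; O5 is blocked, so O1 is fixed without ambiguity.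

Step 8
Reactants: 14 4-bromobenzene-1,3-diol (4-bromoresorcinol)
Product: 15 5-(benzyloxy)-2-bromophenol
Conditions: BnBr (1.0 equiv), K2CO3 (1.1 equiv), acetone, rt to 50 °C
Reagents that add atoms: benzyl bromide, BrCc1ccccc1
Why: Williamson mono-O-alkylation; the hydroxyl para to bromine is the less hindered and its phenoxide the more nucleophilic, so one equivalent of benzyl bromide should mark the future O4', with the regioisomer and the dibenzyl ether removed by chromatography.

Step 9
Reactants: 15 5-(benzyloxy)-2-bromophenol
Product: 16 4-(benzyloxy)-1-bromo-2-(methoxymethoxy)benzene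
Conditions: MOMCl (1.3 equiv), i-Pr2NEt (1.5 equiv), CH2Cl2, 0 °C to rt
Reagents that add atoms: chloromethyl methyl ether (MOMCl), COCCl
Why: Acetal protection of the remaining bromine-flanked phenol, so that O2' is inert in borylation and cross-coupling and is released later together with O5 and O8.

Step 10
Reactants: 16 4-(benzyloxy)-1-bromo-2-(methoxymethoxy)benzene
Product: 17 2-[4-(benzyloxy)-2-(methoxymethoxy)phenyl]-4,4,5,5-tetramethyl-1,3,2-dioxaborolane
Conditions: B2pin2 (1.3 equiv), Pd(dppf)Cl2 (3 mol%), KOAc (3 equiv), 1,4-dioxane, 90 °C
Reagents that add atoms: bis(pinacolato)diboron, CC1(C)OB(OC1(C)C)B1OC(C)(C)C(C)(C)O1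
Why: Miyaura borylation of the aryl bromide (oxidative addition, acetate-assisted transmetalation with the diboron reagent, reductive elimination); the pinacol ester is preferred because 2,4-dioxygenated arylboronic acids protodeboronate easily.

Step 11
Reactants: 13 6-(3-hydroxy-3-methylbutyl)-3-iodo-5,8-bis(methoxymethoxy)-4H-chromen-4-one; 17 2-[4-(benzyloxy)-2-(methoxymethoxy)phenyl]-4,4,5,5-tetramethyl-1,3,2-dioxaborolane
Product: 18 3-[4-(benzyloxy)-2-(methoxymethoxy)phenyl]-6-(3-hydroxy-3-methylbutyl)-5,8-bis(methoxymethoxy)-4H-chromen-4-one
Conditions: Pd(dppf)Cl2 (5 mol%), K3PO4 (3 equiv), 1,4-dioxane/H2O 9:1, 70 °C, argon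
Reagents that add atoms: none
Why: Suzuki–Miyaura coupling of a 3-iodochromone with an ortho-alkoxymethoxy arylboronate, the standard isoflavone construction; phosphate with little water limits hydroxide attack at C2.

Step 12
Reactants: 18 3-[4-(benzyloxy)-2-(methoxymethoxy)phenyl]-6-(3-hydroxy-3-methylbutyl)-5,8-bis(methoxymethoxy)-4H-chromen-4-one
Product: 19 3-[4-(benzyloxy)-2-hydroxyphenyl]-5,8-dihydroxy-6-(3-hydroxy-3-methylbutyl)-4H-chromen-4-one
Conditions: HCl (3 M in MeOH)/THF 1:1, 0 °C to rt, argon, degassed solvents
Reagents that add atoms: none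
Why: Acid-catalysed acetal exchange with methanol frees O5, O8 and O2' while the benzyl ether stays; low temperature and moderate acid strength are chosen to keep the tertiary alcohol from ionising, and air is excluded for the sake of the hydroquinone.

Step 13
Reactants: 19 3-[4-(benzyloxy)-2-hydroxyphenyl]-5,8-dihydroxy-6-(3-hydroxy-3-methylbutyl)-4H-chromen-4-one
Product: 20 3-[4-(benzyloxy)-2-(triisopropylsilyloxy)phenyl]-5-hydroxy-6-(3-hydroxy-3-methylbutyl)-8-(triisopropylsilyloxy)-4H-chromen-4-one
Conditions: TIPSCl (3 equiv), imidazole (6 equiv), DMAP (cat.), DMF, rt to 40 °C, argon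
Reagents that add atoms: chlorotriisopropylsilane (TIPSCl), CC(C)[Si](Cl)(C(C)C)C(C)C
Why: Silylation of the two accessible phenols; the chelated, doubly flanked 5-OH and the tertiary alcohol should not react with the bulky chlorosilane, so the selectivity rests on hydrogen bonding and sterics.

Step 14
Reactants: 20 3-[4-(benzyloxy)-2-(triisopropylsilyloxy)phenyl]-5-hydroxy-6-(3-hydroxy-3-methylbutyl)-8-(triisopropylsilyloxy)-4H-chromen-4-one
Product: 21 5-hydroxy-6-(3-hydroxy-3-methylbutyl)-3-[4-hydroxy-2-(triisopropylsilyloxy)phenyl]-8-(triisopropylsilyloxy)-4H-chromen-4-one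
Conditions: H2 (1 atm), 10% Pd/C, EtOAc, rt
Reagents that add atoms: none
Why: Hydrogenolysis of the aryl benzyl ether exposes O4' alone; aryl silyl ethers are inert, and the trisubstituted vinylogous-ester C2=C3 bond is reduced far more slowly, so the reaction is stopped at full debenzylation.

Step 15
Reactants: 21 5-hydroxy-6-(3-hydroxy-3-methylbutyl)-3-[4-hydroxy-2-(triisopropylsilyloxy)phenyl]-8-(triisopropylsilyloxy)-4H-chromen-4-one; 22 3-chloro-3-methylbut-1-yne
Product: 23 5-hydroxy-6-(3-hydroxy-3-methylbutyl)-3-[4-(2-methylbut-3-yn-2-yloxy)-2-(triisopropylsilyloxy)phenyl]-8-(triisopropylsilyloxy)-4H-chromen-4-one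
Conditions: 22 (1.3 equiv), DBU (1.5 equiv), CuCl2·2H2O (1 mol%), MeCN, 0 °C
Reagents that add atoms: none
Why: Copper-catalysed propargylic substitution: the copper acetylide of 22 ionises to a copper allenylidene that the 4'-phenoxide captures at the tertiary carbon; O5 is chelated and hindered, O8 and O2' are silylated, and the aliphatic alcohol is not deprotonated by DBU.

Step 16
Reactants: 23 5-hydroxy-6-(3-hydroxy-3-methylbutyl)-3-[4-(2-methylbut-3-yn-2-yloxy)-2-(triisopropylsilyloxy)phenyl]-8-(triisopropylsilyloxy)-4H-chromen-4-one
Product: 24 3-[2,2-dimethyl-7-(triisopropylsilyloxy)-2H-chromen-6-yl]-5-hydroxy-6-(3-hydroxy-3-methylbutyl)-8-(triisopropylsilyloxy)-4H-chromen-4-one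
Conditions: Ph3PAuNTf2 (2 mol%), CH2Cl2, rt
Reagents that add atoms: none
Why: The cationic monovalent gold centre of Ph3PAuNTf2 binds the terminal alkyne, and C5' of the electron-rich ring B attacks the terminal alkyne carbon in a Friedel–Crafts sense; rearomatisation and protodeauration of the vinylgold species give the 2H-chromene and release the catalyst. The closest known reaction type is the gold- or platinum-catalysed intramolecular hydroarylation of aryl propargyl ethers to 2H-chromenes. Ring D closes in the 6-endo-dig mode; the gem-dimethyl group favours the folded conformer, and the 5-exo alternative would require attack at the internal carbon next to the quaternary centre. No stereocentre is formed. The step needs site selectivity between the two carbons ortho to O4': C3' is the more electron-rich but is shielded by the triisopropylsilyl ether on O2', whereas C5' is para to O2' and open, so closure toward C5' is expected. It also needs chemoselectivity against the free hydroxyls: the 5-OH is held in its hydrogen bond and the tertiary alcohol is remote, so neither can reach the activated alkyne. The ether C–O bond is never broken, unlike in a thermal Claisen sequence, and the neutral, non-oxidising conditions leave the silyl ethers and the hydroquinone monoether intact.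

Step 17
Reactants: 24 3-[2,2-dimethyl-7-(triisopropylsilyloxy)-2H-chromen-6-yl]-5-hydroxy-6-(3-hydroxy-3-methylbutyl)-8-(triisopropylsilyloxy)-4H-chromen-4-one
Product: 25 5,8-dihydroxy-3-(7-hydroxy-2,2-dimethyl-2H-chromen-6-yl)-6-(3-hydroxy-3-methylbutyl)-4H-chromen-4-one
Conditions: Bu4NF/AcOH (1:1, 3 equiv), THF, 0 °C, argon; aq. NH4Cl/Na2S2O4 work-up
Reagents that add atoms: none
Why: Fluoride-induced cleavage of the two aryl silyl ethers; the acetic acid buffer keeps the phenoxides protonated, which prevents opening at C2 and air oxidation of the liberated hydroquinone, and nothing present is acidic enough to affect the chromene or the tertiary alcohol.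

## Compound list

1 | 2,5-dihydroxybenzaldehyde | O=Cc1cc(O)ccc1O | starting material
2 | 2,5-bis(methoxymethoxy)benzaldehyde | O=Cc1cc(OCOC)ccc1OCOC | intermediate
3 | 2,5-bis(methoxymethoxy)phenyl formate | O=COc1cc(OCOC)ccc1OCOC | intermediate
4 | 2,5-bis(methoxymethoxy)phenol | Oc1cc(OCOC)ccc1OCOC | intermediate
5 | 4-iodo-2,5-bis(methoxymethoxy)phenol | Oc1cc(OCOC)c(I)cc1OCOC | intermediate
6 | 2-methylbut-3-en-2-ol | CC(C)(O)C=C | starting material
7 | 4-(9-borabicyclo[3.3.1]nonan-9-yl)-2-methylbutan-2-ol | CC(C)(O)CCB1C2CCCC1CCC2 | intermediate
8 | 4-(3-hydroxy-3-methylbutyl)-2,5-bis(methoxymethoxy)phenol | CC(C)(O)CCc1cc(OCOC)c(O)cc1OCOC | intermediate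
9 | 4-(3-hydroxy-3-methylbutyl)-2-iodo-3,6-bis(methoxymethoxy)phenol | CC(C)(O)CCc1cc(OCOC)c(O)c(I)c1OCOC | intermediate
10 | 2-(1-ethoxyethenyl)-4-(3-hydroxy-3-methylbutyl)-3,6-bis(methoxymethoxy)phenol | CCOC(=C)c1c(O)c(OCOC)cc(CCC(C)(C)O)c1OCOC | intermediate
11 | 1-[2-hydroxy-5-(3-hydroxy-3-methylbutyl)-3,6-bis(methoxymethoxy)phenyl]ethan-1-one | CC(=O)c1c(O)c(OCOC)cc(CCC(C)(C)O)c1OCOC | intermediate
12 | (2E)-3-(dimethylamino)-1-[2-hydroxy-5-(3-hydroxy-3-methylbutyl)-3,6-bis(methoxymethoxy)phenyl]prop-2-en-1-one | CN(C)/C=C/C(=O)c1c(O)c(OCOC)cc(CCC(C)(C)O)c1OCOC | intermediate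
13 | 6-(3-hydroxy-3-methylbutyl)-3-iodo-5,8-bis(methoxymethoxy)-4H-chromen-4-one | CC(C)(O)CCc1cc(OCOC)c2occ(I)c(=O)c2c1OCOC | intermediate
14 | 4-bromobenzene-1,3-diol (4-bromoresorcinol) | Oc1ccc(Br)c(O)c1 | starting material
15 | 5-(benzyloxy)-2-bromophenol | Oc1cc(OCc2ccccc2)ccc1Br | intermediate
16 | 4-(benzyloxy)-1-bromo-2-(methoxymethoxy)benzene | COCOc1cc(OCc2ccccc2)ccc1Br | intermediate
17 | 2-[4-(benzyloxy)-2-(methoxymethoxy)phenyl]-4,4,5,5-tetramethyl-1,3,2-dioxaborolane | COCOc1cc(OCc2ccccc2)ccc1B1OC(C)(C)C(C)(C)O1 | intermediate
18 | 3-[4-(benzyloxy)-2-(methoxymethoxy)phenyl]-6-(3-hydroxy-3-methylbutyl)-5,8-bis(methoxymethoxy)-4H-chromen-4-one | CC(C)(O)CCc1cc(OCOC)c2occ(-c3ccc(OCc4ccccc4)cc3OCOC)c(=O)c2c1OCOC | intermediate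
19 | 3-[4-(benzyloxy)-2-hydroxyphenyl]-5,8-dihydroxy-6-(3-hydroxy-3-methylbutyl)-4H-chromen-4-one | CC(C)(O)CCc1cc(O)c2occ(-c3ccc(OCc4ccccc4)cc3O)c(=O)c2c1O | intermediate
20 | 3-[4-(benzyloxy)-2-(triisopropylsilyloxy)phenyl]-5-hydroxy-6-(3-hydroxy-3-methylbutyl)-8-(triisopropylsilyloxy)-4H-chromen-4-one | CC(C)(O)CCc1cc(O[Si](C(C)C)(C(C)C)C(C)C)c2occ(-c3ccc(OCc4ccccc4)cc3O[Si](C(C)C)(C(C)C)C(C)C)c(=O)c2c1O | intermediate
21 | 5-hydroxy-6-(3-hydroxy-3-methylbutyl)-3-[4-hydroxy-2-(triisopropylsilyloxy)phenyl]-8-(triisopropylsilyloxy)-4H-chromen-4-one | CC(C)(O)CCc1cc(O[Si](C(C)C)(C(C)C)C(C)C)c2occ(-c3ccc(O)cc3O[Si](C(C)C)(C(C)C)C(C)C)c(=O)c2c1O | intermediate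
22 | 3-chloro-3-methylbut-1-yne | CC(C)(Cl)C#C | starting material
23 | 5-hydroxy-6-(3-hydroxy-3-methylbutyl)-3-[4-(2-methylbut-3-yn-2-yloxy)-2-(triisopropylsilyloxy)phenyl]-8-(triisopropylsilyloxy)-4H-chromen-4-one | CC(C)(O)CCc1cc(O[Si](C(C)C)(C(C)C)C(C)C)c2occ(-c3ccc(OC(C)(C)C#C)cc3O[Si](C(C)C)(C(C)C)C(C)C)c(=O)c2c1O | intermediate
24 | 3-[2,2-dimethyl-7-(triisopropylsilyloxy)-2H-chromen-6-yl]-5-hydroxy-6-(3-hydroxy-3-methylbutyl)-8-(triisopropylsilyloxy)-4H-chromen-4-one | CC(C)(O)CCc1cc(O[Si](C(C)C)(C(C)C)C(C)C)c2occ(-c3cc4C=CC(C)(C)Oc4cc3O[Si](C(C)C)(C(C)C)C(C)C)c(=O)c2c1O | intermediate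
25 | 5,8-dihydroxy-3-(7-hydroxy-2,2-dimethyl-2H-chromen-6-yl)-6-(3-hydroxy-3-methylbutyl)-4H-chromen-4-one | CC(C)(O)CCc1cc(O)c2occ(-c3cc4c(cc3O)OC(C)(C)C=C4)c(=O)c2c1O | target

## Step count and least certain steps

Total step count: 17. Longest linear sequence: 14 (steps 1 to 7, then 11 to 17); steps 8 to 10 form the convergent ring-B branch.

Step 16 (key step). The most likely failure is loss of site control in the ring closure, with attack at C3' competing if the silyl ether shields less than expected. The other is stalling of the catalyst, held by the chelating 5-hydroxy-4-keto unit or by traces of amine and chloride from step 15, so that hydration of the activated alkyne by adventitious water takes over. Fallback: ring D is built from the same ether without metal, by the aromatic propargyl Claisen cascade (N,N-diethylaniline, 160 °C). A [3,3] shift to C5' and tautomerisation give the ortho-allenylphenol 5-hydroxy-3-[4-hydroxy-5-(3-methylbuta-1,2-dien-1-yl)-2-(triisopropylsilyloxy)phenyl]-6-(3-hydroxy-3-methylbutyl)-8-(triisopropylsilyloxy)-4H-chromen-4-one F1, which is not isolated and closes by 1,5-hydrogen shift and oxa-6π electrocyclisation. This breaks and re-forms the ether C–O bond, so it is a different bond set and mechanism. It sets out from 23 and comes back at 24.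

Step 6. Oxidative addition at an aryl iodide flanked by a phenoxide and an acetal oxygen may be slow, so that reductive loss of iodine wins; the acidic hydrolysis of the enol ether may also begin to strip the acetal next to the new carbonyl. Fallback without halide or Pd: it sets out from 8, bypasses 9 and returns at 11. Magnesium-mediated ortho-formylation (MgCl2, Et3N, paraformaldehyde, MeCN, reflux) gives 2-hydroxy-5-(3-hydroxy-3-methylbutyl)-3,6-bis(methoxymethoxy)benzaldehyde F2. Excess MeMgBr in THF then gives racemic 2-(1-hydroxyethyl)-4-(3-hydroxy-3-methylbutyl)-3,6-bis(methoxymethoxy)phenol F3, and MnO2 in CH2Cl2 oxidises the benzylic alcohol to 11.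

Step 12. The acid may ionise the tertiary alcohol; the cation would then be captured by the neighbouring 5-OH (closure to a chroman) or by methanol, or it would eliminate. The free hydroquinone may also oxidise during work-up. Fallback under buffered, non-protic conditions: it sets out from 18 and returns at 19. TMSOTf with 2,2'-bipyridyl in CH2Cl2 at 0 °C exchanges the three aryl acetals for silyl ethers and masks the tertiary alcohol at the same time, giving 3-[4-(benzyloxy)-2-(trimethylsilyloxy)phenyl]-6-[3-methyl-3-(trimethylsilyloxy)butyl]-5,8-bis(trimethylsilyloxy)-4H-chromen-4-one F4. Aqueous work-up and a brief citrate-buffered hydrolysis at 0 °C under argon then give 19.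

Step 4. The borane may be consumed by the two hydroxyl groups and transmetalation may be slow, so that protodeiodination of the electron-rich iodophenoxide competes. Fallback in two steps: it sets out from 5 and returns at 8. Sonogashira coupling with commercial 2-methylbut-3-yn-2-ol (Pd(PPh3)2Cl2, CuI, Et3N, 50 °C) gives 4-(3-hydroxy-3-methylbut-1-yn-1-yl)-2,5-bis(methoxymethoxy)phenol F5, and hydrogenation (H2, 10% Pd/C, EtOAc) saturates the alkyne to 8.

Step 8. Discrimination between the two hydroxyls may be insufficient, leading to alkylation at the bromine-flanked oxygen and to double alkylation. Fallback in which the differentiating event is a far bulkier silylation and the benzyl group then enters at the only free oxygen: it sets out from 14, bypasses 15 and returns at 16. TIPSCl (1.0 equiv) and imidazole in DMF at 0 °C give 2-bromo-5-(triisopropylsilyloxy)phenol F6. MOMCl and i-Pr2NEt give [4-bromo-3-(methoxymethoxy)phenoxy]triisopropylsilane F7. Bu4NF in THF at 0 °C gives 4-bromo-3-(methoxymethoxy)phenol F8, and BnBr with K2CO3 in acetone gives 16.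

## Further compounds

F1 | step 16 | 5-hydroxy-3-[4-hydroxy-5-(3-methylbuta-1,2-dien-1-yl)-2-(triisopropylsilyloxy)phenyl]-6-(3-hydroxy-3-methylbutyl)-8-(triisopropylsilyloxy)-4H-chromen-4-one | CC(C)(O)CCc1cc(O[Si](C(C)C)(C(C)C)C(C)C)c2occ(-c3cc(C=C=C(C)C)c(O)cc3O[Si](C(C)C)(C(C)C)C(C)C)c(=O)c2c1O
F2 | step 6 | 2-hydroxy-5-(3-hydroxy-3-methylbutyl)-3,6-bis(methoxymethoxy)benzaldehyde | O=Cc1c(O)c(OCOC)cc(CCC(C)(C)O)c1OCOC
F3 | step 6 | racemic 2-(1-hydroxyethyl)-4-(3-hydroxy-3-methylbutyl)-3,6-bis(methoxymethoxy)phenol | CC(O)c1c(O)c(OCOC)cc(CCC(C)(C)O)c1OCOC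
F4 | step 12 | 3-[4-(benzyloxy)-2-(trimethylsilyloxy)phenyl]-6-[3-methyl-3-(trimethylsilyloxy)butyl]-5,8-bis(trimethylsilyloxy)-4H-chromen-4-one | CC(C)(O[Si](C)(C)C)CCc1cc(O[Si](C)(C)C)c2occ(-c3ccc(OCc4ccccc4)cc3O[Si](C)(C)C)c(=O)c2c1O[Si](C)(C)C
F5 | step 4 | 4-(3-hydroxy-3-methylbut-1-yn-1-yl)-2,5-bis(methoxymethoxy)phenol | CC(C)(O)C#Cc1cc(OCOC)c(O)cc1OCOC
F6 | step 8 | 2-bromo-5-(triisopropylsilyloxy)phenol | Oc1cc(O[Si](C(C)C)(C(C)C)C(C)C)ccc1Br
F7 | step 8 | [4-bromo-3-(methoxymethoxy)phenoxy]triisopropylsilane | COCOc1cc(O[Si](C(C)C)(C(C)C)C(C)C)ccc1Br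
F8 | step 8 | 4-bromo-3-(methoxymethoxy)phenol | COCOc1cc(O)ccc1Br
A1 | alternative 1 | 2-(acetyloxy)-3,6-bis(methoxymethoxy)-5-[3-methyl-3-(triethylsilyloxy)butyl]benzoyl chloride | CC(=O)Oc1c(OCOC)cc(CCC(C)(C)O[Si](CC)(CC)CC)c(OCOC)c1C(Cl)=O
A2 | alternative 1 | 4-[(E)-2-[2,2-dimethyl-7-(methoxymethoxy)-2H-chromen-6-yl]ethenyl]morpholine | COCOc1cc2OC(C)(C)C=Cc2cc1/C=C/N1CCOCC1
A3 | alternative 1 | 3-[2,2-dimethyl-7-(methoxymethoxy)-2H-chromen-6-yl]-5,8-bis(methoxymethoxy)-6-[3-methyl-3-(triethylsilyloxy)butyl]-4H-chromen-4-one | CC(C)(O[Si](CC)(CC)CC)CCc1cc(OCOC)c2occ(-c3cc4C=CC(C)(C)Oc4cc3OCOC)c(=O)c2c1OCOC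
A4 | alternative 2 | 6-[(dimethylamino)methyl]-3-[2,2-dimethyl-7-(methoxymethoxy)-2H-chromen-6-yl]-5-hydroxy-8-(methoxymethoxy)-4H-chromen-4-one | CN(C)Cc1cc(OCOC)c2occ(-c3cc4C=CC(C)(C)Oc4cc3OCOC)c(=O)c2c1O
A5 | alternative 2 | 3-[2,2-dimethyl-7-(methoxymethoxy)-2H-chromen-6-yl]-8-(methoxymethoxy)-6-methylidene-4H-chromene-4,5(6H)-dione | C=C1C=C(OCOC)C2=C(C1=O)C(=O)C(=CO2)c1cc2C=CC(C)(C)Oc2cc1OCOC
A6 | alternative 2 | 2-methoxypropene | COC(C)=C
A7 | alternative 2 | racemic 2-methoxy-2-methyl-3,4-dihydro-2H-pyran ketal fused through O5 and C6 to 3-[2,2-dimethyl-7-(methoxymethoxy)-2H-chromen-6-yl]-8-(methoxymethoxy)-4H-chromen-4-one | COC1(C)CCc2cc(OCOC)c3occ(-c4cc5C=CC(C)(C)Oc5cc4OCOC)c(=O)c3c2O1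
A8 | alternative 2 | 3-[2,2-dimethyl-7-(methoxymethoxy)-2H-chromen-6-yl]-5-hydroxy-8-(methoxymethoxy)-6-(3-oxobutyl)-4H-chromen-4-one | CC(=O)CCc1cc(OCOC)c2occ(-c3cc4C=CC(C)(C)Oc4cc3OCOC)c(=O)c2c1O
A9 | alternative 3 | 2-[7-(tert-butyldimethylsilyloxy)-2,2-dimethyl-2H-chromen-6-yl]-3-hydroxy-1-[2-hydroxy-3-(3-hydroxy-3-methylbutyl)-5-methoxyphenyl]prop-2-en-1-one (enol form, geometry mobile) | COc1cc(CCC(C)(C)O)c(O)c(C(=O)C(=CO)c2cc3C=CC(C)(C)Oc3cc2O[Si](C)(C)C(C)(C)C)c1
A10 | alternative 3 | 2-{2-[7-(tert-butyldimethylsilyloxy)-2,2-dimethyl-2H-chromen-6-yl]-3-hydroxyprop-2-enoyl}-6-(3-hydroxy-3-methylbutyl)cyclohexa-2,5-diene-1,4-dione | CC(C)(O)CCC1=CC(=O)C=C(C(=O)C(=CO)c2cc3C=CC(C)(C)Oc3cc2O[Si](C)(C)C(C)(C)C)C1=O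
A11 | alternative 3 | 3-[7-(tert-butyldimethylsilyloxy)-2,2-dimethyl-2H-chromen-6-yl]-5,8-dihydroxy-6-(3-hydroxy-3-methylbutyl)-4H-chromen-4-one | CC(C)(O)CCc1cc(O)c2occ(-c3cc4C=CC(C)(C)Oc4cc3O[Si](C)(C)C(C)(C)C)c(=O)c2c1O
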